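**Strategy.** Ring A (C1, C14, C13, C12, C11, C10) is cut into a C13–C14–C1 β-keto ester and a C10–C11–C12 enal. The design exploits the oxygens on C2 and C9, which flank the C1–C10 fusion bond: they are joined as an ester (C2 carbonyl to O9), a bond absent from the target. With substoichiometric base the tethered keto ester adds to C10, a carbonate leaves from C20, and the C13 enolate closes onto the C12 aldehyde, so C1–C10 and C12–C13 form in one operation and C9 relays its configuration to C10, C1, C12 and C13. The lactone is later opened at C2; a Nozaki–Hiyama–Kishi reaction closes the ten-membered ring at C5–C6.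

Key step: step 10

Remark (numbering and configuration): briarane numbering is used for every compound. C1 is the quaternary carbon (methyl C15); ring A is C1, C14, C13, C12, C11 (bearing C20), C10; the ten-membered ring is C1–C10 (C16 on C5, Cl on C6); the lactone is C7, C8, C17 (methyl C18), C19. The target SMILES is taken as the absolute configuration, and "as in the target" refers to it.

**Step 1**
Reactants: 1 methyl 3,4-O-isopropylidene-L-threonate
Product: 2 methyl 2-O-triethylsilyl-3,4-O-isopropylidene-L-threonate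
Conditions: Et3SiCl, imidazole, DMF, 0 °C to rt
Reagents that add atoms: chlorotriethylsilane, CC[Si](Cl)(CC)CC
Why: Imidazole-promoted silyl ether formation at the only free hydroxyl (the later O8); no stereocentre is touched.

**Step 2**
Reactants: 2 methyl 2-O-triethylsilyl-3,4-O-isopropylidene-L-threonate
Product: 3 2-O-triethylsilyl-3,4-O-isopropylidene-L-threose
Conditions: i-Bu2AlH (1.05 equiv), CH2Cl2, −78 °C; aq. potassium sodium tartrate
Reagents that add atoms: none
Why: Partial ester reduction stops at the aluminium hemiacetal at −78 °C and should release the α-silyloxy aldehyde on work-up without epimerisation at C8.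

**Step 3**
Reactants: 3 2-O-triethylsilyl-3,4-O-isopropylidene-L-threose
Product: 4 (3S,4S)-4-[(4S)-2,2-dimethyl-1,3-dioxolan-4-yl]-4-(triethylsilyloxy)but-1-en-3-ol
Conditions: CH2=CHMgBr, THF, −78 °C
Reagents that add atoms: vinylmagnesium bromide, C=C[Mg]Br
Why: Grignard addition under Felkin–Anh control (C8–OSi bond anti to the incoming vinyl group) should give mainly the 8,9-anti alcohol, which has the C9 configuration of the target; the minor epimer is removed by chromatography.

**Step 4**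
Reactants: 5 ethyl 4-chloro-3-oxobutanoate
Product: 6 ethyl 4-[(4-methoxybenzyl)oxy]-3-oxobutanoate
Conditions: 4-methoxybenzyl alcohol, NaH (2.2 equiv), THF, 0 °C to rt
Reagents that add atoms: 4-methoxybenzyl alcohol, COc1ccc(CO)cc1
Why: Williamson-type substitution of the primary chloride by the sodium alkoxide, while the keto ester is held as its enolate and so shielded from attack.

**Step 5**
Reactants: 6 ethyl 4-[(4-methoxybenzyl)oxy]-3-oxobutanoate
Product: 7 ethyl 4-[(4-methoxybenzyl)oxy]-2-methyl-3-oxobutanoate (racemic)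
Conditions: MeI (1.0 equiv), K2CO3, acetone, rt
Reagents that add atoms: iodomethane, CI
Why: C-Alkylation of the β-keto ester enolate installs C15; the new centre is racemic and is later erased as an enolate.

**Step 6**
Reactants: 4 the C9 allylic alcohol; 7 ethyl 4-[(4-methoxybenzyl)oxy]-2-methyl-3-oxobutanoate
Product: 8 O9 β-keto ester (4-[(4-methoxybenzyl)oxy]-2-methyl-3-oxobutanoate of 4, both C1 epimers)
Conditions: 7 (1.5 equiv), DMAP (0.2 equiv), toluene, 110 °C, 4 Å molecular sieves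
Reagents that add atoms: none
Why: DMAP-catalysed transesterification of an enolisable β-keto ester (through its acyl ketene) should acylate the secondary allylic hydroxyl and so create the temporary C2–O9 tether.

**Step 7**
Reactants: 9 2-methylidenepropane-1,3-diol
Product: 10 tert-butyl 2-(hydroxymethyl)prop-2-en-1-yl carbonate
Conditions: Boc2O (0.9 equiv), DMAP (0.05 equiv), MeCN, 0 °C
Reagents that add atoms: di-tert-butyl dicarbonate, CC(C)(C)OC(=O)OC(=O)OC(C)(C)C
Why: Statistical mono-carbonate formation on a symmetric diol; unreacted diol is recycled.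

**Step 8**
Reactants: 10 tert-butyl 2-(hydroxymethyl)prop-2-en-1-yl carbonate
Product: 11 tert-butyl 2-formylprop-2-en-1-yl carbonate
Conditions: MnO2, CH2Cl2, rt
Reagents that add atoms: none
Why: Selective oxidation of a primary allylic alcohol to the 2-substituted acrolein, which is used at once.

**Step 9**
Reactants: 8 O9 β-keto ester; 11 tert-butyl 2-formylprop-2-en-1-yl carbonate
Product: 12 (E)-enal carbonate (8 in which the vinyl CH2 is replaced by C11 bearing the C12 aldehyde and the C20 CH2–OCO2t-Bu arm; CHO trans to C9)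
Conditions: 11 (4 equiv), RuCl2(H2IMes)(=CH-C6H4-2-O-i-Pr) (second-generation Hoveyda–Grubbs catalyst, 10 mol%), CH2Cl2, 40 °C
Reagents that add atoms: none
Why: Olefin cross-metathesis of a terminal alkene with an excess of a 1,1-disubstituted enal, as known for methacrolein, should give the trisubstituted E-enal.

**Step 10**
Reactants: 12 (E)-enal carbonate
Product: 14 bicyclic aldol lactone (ring A with C14 ketone, equatorial 13-OPMB, axial 12-OH and C11 methylidene, trans-fused to the C2(=O)–O9 γ-lactone), via methylidene enal lactone 13 (not isolated)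
Conditions: Cs2CO3 (0.5 equiv), MeCN, −20 to 0 °C; AcOH quench
Reagents that add atoms: none
Why: Cs2CO3 deprotonates C1 of the β-keto ester, which adds 5-exo-trig to C10 of the enal (intramolecular Michael addition); the aldehyde enolate expels tert-butyl carbonate from C20 (E1cB, overall SN2′) to give 13, and the tert-butoxide released with CO2 enolises the C14 ketone towards C13, which closes onto the C12 aldehyde (6-enolendo-exo-trig aldol). The closest known reaction types are the base-mediated cyclisation of acetoacetates of γ-hydroxy enoates to γ-lactones and the Michael/aldol [3+3] annulation of β-keto esters with enals. The lactone closes with H9 in the plane of the C10=C11 bond (A(1,3) strain against the C20 arm), so C1 enters the enal face syn to O9 and anti to the C8 chain, and C9 thereby sets C10 (C8 and C11 trans on the lactone). At C1 an open, non-chelated transition state (caesium counter-ion, MeCN) should place C11 over the C15 methyl and not over the enolate C14–O unit, which gives the trans ring fusion. C12 and C13 follow from the locked chair: the aldehyde reacts from its s-trans conformer to give the axial 12-OH, which avoids A(1,3) strain with the methylidene, and the epimerisable 13-OPMB settles equatorial, cis to it. The step needs 1,2- and not 1,4-closure of the C13 enolate (onto C12, not C20) and survival of the aldol; the faster exo attack on the aldehyde, the only weakly basic medium and an acid quench as soon as 13 is consumed should secure both.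

**Step 11**
Reactants: 14 bicyclic aldol lactone
Product: 15 12-O-tert-butyldimethylsilyl ether of 14
Conditions: t-BuMe2SiOTf, 2,6-lutidine, CH2Cl2, −78 to −20 °C
Reagents that add atoms: tert-butyldimethylsilyl triflate, CC(C)(C)[Si](C)(C)OS(=O)(=O)C(F)(F)F
Why: Silyl triflate etherification of the secondary aldol hydroxyl blocks retro-aldol cleavage and puts a bulky axial group over one face of the C14 ketone.

**Step 12**
Reactants: 15 12-O-silyl keto lactone
Product: 16 14-alcohol (axial 14-OH, cis to O13 and O12)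
Conditions: LiBH(s-Bu)3, THF, −78 °C; AcOH quench at −78 °C
Reagents that add atoms: none
Why: Bulky hydride reduction; the syn-axial 12-OSi group blocks axial attack, so hydride should enter equatorially from the face of the C15 methyl and give the axial C14 alcohol, while the hindered lactone is untouched at −78 °C.

**Step 13**
Reactants: 17 (1-bromovinyl)trimethylsilane
Product: 19 3-(trimethylsilyl)but-3-en-1-ol, via 1-(trimethylsilyl)vinylmagnesium bromide 18 (not isolated)
Conditions: Mg, THF, 40 °C; then ethylene oxide, CuI (10 mol%), −30 to 0 °C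
Reagents that add atoms: ethylene oxide, C1CO1
Why: Grignard formation followed by copper-catalysed epoxide opening gives the C3–C5/C16 unit as a two-carbon-homologated alcohol.

**Step 14**
Reactants: 19 3-(trimethylsilyl)but-3-en-1-ol
Product: 20 (4-iodobut-1-en-2-yl)trimethylsilane
Conditions: I2, PPh3, imidazole, CH2Cl2, 0 °C
Reagents that add atoms: iodine, II
Why: Appel-type iodination of a primary alcohol.

**Step 15**
Reactants: 16 14-hydroxy lactone; 20 (4-iodobut-1-en-2-yl)trimethylsilane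
Product: 22 C2 ketone diol (ring A bearing at C1 the 4-(trimethylsilyl)pent-4-enoyl chain C2–C5/C16 and at C10 the C9(OH)–C8(OSiEt3)–C7/C6 acetonide chain), via 3-(trimethylsilyl)but-3-enyllithium 21 (not isolated)
Conditions: 20 (2.5 equiv), t-BuLi (5 equiv), Et2O/pentane, −78 °C; then 16, THF, −78 °C; AcOH quench at −78 °C
Reagents that add atoms: none
Why: Iodine–lithium exchange and addition of the alkyllithium to the lactone carbonyl (one equivalent is spent on the 14-OH); the tetrahedral lithium hemiketal persists at −78 °C, so the reaction should stop at the C2 ketone and cleave the temporary C2–O9 bond.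

**Step 16**
Reactants: 22 C2 ketone diol
Product: 23 9,14-diacetate of 22
Conditions: Ac2O, DMAP, pyridine, CH2Cl2, rt
Reagents that add atoms: acetic anhydride, CC(=O)OC(C)=O
Why: DMAP-catalysed acetylation of both secondary hydroxyls; O9 should react through the open hydroxy ketone form of the lactol equilibrium.

**Step 17**
Reactants: 23 9,14-diacetate
Product: 24 (2S)-alcohol
Conditions: (R)-2-methyl-CBS-oxazaborolidine [(R)-1-methyl-3,3-diphenyltetrahydro-1H,3H-pyrrolo[1,2-c][1,3,2]oxazaborole] (0.5 equiv), catecholborane, toluene, −78 °C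
Reagents that add atoms: none
Why: Corey–Bakshi–Shibata reduction; the quaternary C1 acts as the large and the C3 methylene as the small group, so the (R)-catalyst should deliver the (2S)-alcohol by reagent control.

**Step 18**
Reactants: 24 (2S)-alcohol
Product: 25 2,9,14-triacetate
Conditions: Ac2O, DMAP, Et3N, CH2Cl2, rt
Reagents that add atoms: acetic anhydride, CC(=O)OC(C)=O
Why: DMAP-catalysed acetylation of the hindered secondary 2-OH.

**Step 19**
Reactants: 25 2,9,14-triacetate
Product: 26 13-alcohol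
Conditions: DDQ, CH2Cl2/aq. pH 7 phosphate buffer, 0 °C
Reagents that add atoms: none
Why: Oxidative cleavage of the 4-methoxybenzyl ether; silyl ethers, acetonide and alkenes are inert to DDQ.

**Step 20**
Reactants: 26 13-alcohol
Product: 27 13-(4-methylpentanoate)
Conditions: 4-methylpentanoyl chloride, DMAP, pyridine, CH2Cl2, 0 °C to rt
Reagents that add atoms: 4-methylpentanoyl chloride, CC(C)CCC(Cl)=O
Why: Acylation of the equatorial 13-OH with an acid chloride under nucleophilic catalysis.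

**Step 21**
Reactants: 27 13-(4-methylpentanoate)
Product: 28 2-iodoalkene (C5–I, C5=C16)
Conditions: N-iodosuccinimide, MeCN/ClCH2CN (4:1), 0 °C to rt
Reagents that add atoms: N-iodosuccinimide, O=C1CCC(=O)N1I
Why: Iododesilylation of the vinylsilane (ipso-substitution); it is placed here because no free hydroxyl is present that could add to the C11=C20 alkene.

**Step 22**
Reactants: 28 2-iodoalkene
Product: 29 8-alcohol
Conditions: HF·pyridine, pyridine, THF, 0 °C
Reagents that add atoms: none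
Why: Buffered fluoride should cleave the secondary triethylsilyl ether faster than the hindered axial tert-butyldimethylsilyl ether.

**Step 23**
Reactants: 29 8-alcohol
Product: 30 8-ketone
Conditions: Dess–Martin periodinane, NaHCO3, CH2Cl2, 0 °C to rt
Reagents that add atoms: none
Why: Buffered Dess–Martin oxidation of the secondary alcohol, mild enough to leave the α-centres C7 and C9 unepimerised.

**Step 24**
Reactants: 30 8-ketone
Product: 31 6,7-diol
Conditions: AcOH/H2O (4:1), 45 °C
Reagents that add atoms: none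
Why: Acid hydrolysis of the terminal isopropylidene acetal; the silyl ether at C12, the esters and the iodoalkene tolerate aqueous acetic acid.

**Step 25**
Reactants: 31 6,7-diol
Product: 32 6-O-triethylsilyl ether (7-hydroxy-8-ketone)
Conditions: Et3SiCl, imidazole, CH2Cl2, −40 °C
Reagents that add atoms: chlorotriethylsilane, CC[Si](Cl)(CC)CC
Why: Selective silylation of the primary hydroxyl over the secondary α-ketol hydroxyl.

**Step 26**
Reactants: 32 6-O-triethylsilyl ether
Product: 33 7-O-(2-bromopropanoyl) ester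
Conditions: 2-bromopropanoyl bromide, pyridine, CH2Cl2, −40 °C
Reagents that add atoms: 2-bromopropanoyl bromide, CC(Br)C(Br)=O
Why: Acylation of the α-ketol hydroxyl places the C17–C19 unit on O7 and so fixes the regiochemistry of the lactone.

**Step 27**
Reactants: 33 7-O-(2-bromopropanoyl) ester
Product: 34 hydroxy lactone (C7, C8, C17 as in the target; 6-OSiEt3)
Conditions: Zn dust (activated with Me3SiCl), THF, 0 °C to rt
Reagents that add atoms: none
Why: Intramolecular Reformatsky reaction; the zinc enolate adds to the adjacent C8 ketone and closes the γ-lactone, and the reversible zinc aldolate should settle with C9 trans to C6 and the C18 methyl trans to C9, which sets C8 and C17.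

**Step 28**
Reactants: 34 hydroxy lactone
Product: 35 6-alcohol
Conditions: HF·pyridine, pyridine, THF, 0 °C
Reagents that add atoms: none
Why: Selective fluoride cleavage of the primary triethylsilyl ether in the presence of the hindered secondary silyl ether.

**Step 29**
Reactants: 35 6-alcohol
Product: 36 6-aldehyde
Conditions: Dess–Martin periodinane, NaHCO3, CH2Cl2, 0 °C
Reagents that add atoms: none
Why: Mild oxidation to the α-acyloxy aldehyde, which is used at once to avoid epimerisation at C7.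

**Step 30**
Reactants: 36 6-aldehyde
Product: 37 ten-membered carbocycle, 6-alcohol (both C6 epimers)
Conditions: CrCl2 (10 equiv), NiCl2 (0.1 equiv), DMSO/THF, rt, 0.002 M, slow addition
Reagents that add atoms: none
Why: Intramolecular Nozaki–Hiyama–Kishi reaction; the alkenylchromium species formed from the 2-iodoalkene adds to the C6 aldehyde at high dilution and closes the ten-membered ring with C5=C16 in place, and both C6 epimers are usable because C6 is oxidised next.

**Step 31**
Reactants: 37 macrocyclic 6-alcohol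
Product: 38 5(16)-en-6-one
Conditions: Dess–Martin periodinane, NaHCO3, CH2Cl2, rt
Reagents that add atoms: none
Why: Oxidation of the secondary allylic alcohol converges both epimers to one enone; the tertiary 8-OH cannot be oxidised.

**Step 32**
Reactants: 38 5(16)-en-6-one
Product: 39 (6R)-alcohol
Conditions: NaBH4, CeCl3·7H2O, MeOH/THF, −78 °C
Reagents that add atoms: none
Why: Luche 1,2-reduction; Felkin–Anh attack of hydride anti to the C7–O bond should give the (6R)-alcohol, the epimer needed for an inverting substitution.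

**Step 33**
Reactants: 39 (6R)-alcohol
Product: 40 (6S)-chloride
Conditions: PPh3, hexachloroacetone, CH2Cl2, −20 to 0 °C
Reagents that add atoms: hexachloroacetone, ClC(Cl)(Cl)C(=O)C(Cl)(Cl)Cl
Why: Appel-type chlorination of a secondary allylic alcohol, which proceeds by SN2 with inversion and without allylic transposition; the tertiary 8-OH does not react.

**Step 34**
Reactants: 40 (6S)-chloride
Product: 41 12-alcohol
Conditions: HF·pyridine, THF, 0 °C to rt
Reagents that add atoms: none
Why: Fluoride cleavage of the last silyl ether frees the allylic 12-OH; acetates, lactone and allylic chloride are stable to it.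

**Step 35**
Reactants: 41 12-alcohol
Product: 42 11,20-epoxide (epoxide oxygen cis to 12-OH)
Conditions: VO(acac)2 (5 mol%), t-BuOOH, CH2Cl2, 0 °C to rt
Reagents that add atoms: tert-butyl hydroperoxide, CC(C)(C)OO
Why: Hydroxyl-directed epoxidation; the vanadium alkoxide of the axial allylic 12-OH delivers oxygen to the same face of C11=C20 and sets C11, while the C5=C16 alkene, which lacks an allylic hydroxyl and is deactivated by chlorine, is left alone.

**Step 36**
Reactants: 42 epoxy alcohol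
Product: 43 CNP0196150.1 (target)
Conditions: Ac2O, DMAP (cat.), pyridine, 0 °C to rt
Reagents that add atoms: acetic anhydride, CC(=O)OC(C)=O
Why: Acetylation of the secondary 12-OH; the tertiary 8-OH is far slower and should stay free.

**Compound list**

1 | methyl 3,4-O-isopropylidene-L-threonate, methyl (2R)-2-[(4S)-2,2-dimethyl-1,3-dioxolan-4-yl]-2-hydroxyacetate | COC(=O)[C@H](O)[C@@H]1COC(C)(C)O1 | starting material
2 | methyl (2R)-2-[(4S)-2,2-dimethyl-1,3-dioxolan-4-yl]-2-(triethylsilyloxy)acetate | COC(=O)[C@H](O[Si](CC)(CC)CC)[C@@H]1COC(C)(C)O1 | intermediate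
3 | (2R)-2-[(4S)-2,2-dimethyl-1,3-dioxolan-4-yl]-2-(triethylsilyloxy)acetaldehyde | O=C[C@H](O[Si](CC)(CC)CC)[C@@H]1COC(C)(C)O1 | intermediate
4 | (3S,4S)-4-[(4S)-2,2-dimethyl-1,3-dioxolan-4-yl]-4-(triethylsilyloxy)but-1-en-3-ol (C9 carbinol) | C=C[C@H](O)[C@H](O[Si](CC)(CC)CC)[C@@H]1COC(C)(C)O1 | intermediate
5 | ethyl 4-chloro-3-oxobutanoate | CCOC(=O)CC(=O)CCl | starting material
6 | ethyl 4-[(4-methoxybenzyl)oxy]-3-oxobutanoate | CCOC(=O)CC(=O)COCc1ccc(OC)cc1 | intermediate
7 | ethyl 4-[(4-methoxybenzyl)oxy]-2-methyl-3-oxobutanoate (racemic) | CCOC(=O)C(C)C(=O)COCc1ccc(OC)cc1 | intermediate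
8 | O9 β-keto ester of 4 (C1 epimers) | C=C[C@H](OC(=O)C(C)C(=O)COCc1ccc(OC)cc1)[C@H](O[Si](CC)(CC)CC)[C@@H]1COC(C)(C)O1 | intermediate
9 | 2-methylidenepropane-1,3-diol | C=C(CO)CO | starting material
10 | tert-butyl 2-(hydroxymethyl)prop-2-en-1-yl carbonate | C=C(CO)COC(=O)OC(C)(C)C | intermediate
11 | tert-butyl 2-formylprop-2-en-1-yl carbonate | C=C(C=O)COC(=O)OC(C)(C)C | intermediate
12 | (E)-enal carbonate (C10=C11; C12 aldehyde; C20 tert-butyl carbonate; O9 β-keto ester) | O=C/C(COC(=O)OC(C)(C)C)=C/[C@H](OC(=O)C(C)C(=O)COCc1ccc(OC)cc1)[C@H](O[Si](CC)(CC)CC)[C@@H]1COC(C)(C)O1 | intermediate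
13 | methylidene enal lactone (C1, C9, C10 as in the target; C11 cis to C15, trans to C8) | C[C@@]1(C(=O)COCc2ccc(OC)cc2)C(=O)O[C@H]([C@H](O[Si](CC)(CC)CC)[C@@H]2COC(C)(C)O2)[C@H]1C(=C)C=O | intermediate
14 | bicyclic aldol lactone (C1, C9, C10, C12, C13 as in the target) | C[C@@]12C(=O)O[C@H]([C@H](O[Si](CC)(CC)CC)[C@@H]3COC(C)(C)O3)[C@H]1C(=C)[C@H](O)[C@H](OCc1ccc(OC)cc1)C2=O | intermediate
15 | 12-O-tert-butyldimethylsilyl ether of 14 | C[C@@]12C(=O)O[C@H]([C@H](O[Si](CC)(CC)CC)[C@@H]3COC(C)(C)O3)[C@H]1C(=C)[C@H](O[Si](C)(C)C(C)(C)C)[C@H](OCc1ccc(OC)cc1)C2=O | intermediate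
16 | 14-alcohol (C14 as in the target) | C[C@@]12C(=O)O[C@H]([C@H](O[Si](CC)(CC)CC)[C@@H]3COC(C)(C)O3)[C@H]1C(=C)[C@H](O[Si](C)(C)C(C)(C)C)[C@H](OCc1ccc(OC)cc1)[C@@H]2O | intermediate
17 | (1-bromovinyl)trimethylsilane | C=C(Br)[Si](C)(C)C | starting material
18 | 1-(trimethylsilyl)vinylmagnesium bromide | C=C([Mg]Br)[Si](C)(C)C | intermediate
19 | 3-(trimethylsilyl)but-3-en-1-ol | C=C(CCO)[Si](C)(C)C | intermediate
20 | (4-iodobut-1-en-2-yl)trimethylsilane | C=C(CCI)[Si](C)(C)C | intermediate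
21 | 3-(trimethylsilyl)but-3-enyllithium | [Li]CCC(=C)[Si](C)(C)C | intermediate
22 | C2 ketone diol (9-OH, 14-OH; open form) | C=C([Si](C)(C)C)CCC(=O)[C@@]1(C)[C@@H](O)[C@@H](OCc2ccc(OC)cc2)[C@@H](O[Si](C)(C)C(C)(C)C)C(=C)[C@@H]1[C@H](O)[C@H](O[Si](CC)(CC)CC)[C@@H]2COC(C)(C)O2 | intermediate
23 | 9,14-diacetate | C=C([Si](C)(C)C)CCC(=O)[C@@]1(C)[C@@H](OC(C)=O)[C@@H](OCc2ccc(OC)cc2)[C@@H](O[Si](C)(C)C(C)(C)C)C(=C)[C@@H]1[C@H](OC(C)=O)[C@H](O[Si](CC)(CC)CC)[C@@H]2COC(C)(C)O2 | intermediate
24 | (2S)-alcohol | C=C([Si](C)(C)C)CC[C@H](O)[C@@]1(C)[C@@H](OC(C)=O)[C@@H](OCc2ccc(OC)cc2)[C@@H](O[Si](C)(C)C(C)(C)C)C(=C)[C@@H]1[C@H](OC(C)=O)[C@H](O[Si](CC)(CC)CC)[C@@H]2COC(C)(C)O2 | intermediate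
25 | 2,9,14-triacetate | C=C([Si](C)(C)C)CC[C@H](OC(C)=O)[C@@]1(C)[C@@H](OC(C)=O)[C@@H](OCc2ccc(OC)cc2)[C@@H](O[Si](C)(C)C(C)(C)C)C(=C)[C@@H]1[C@H](OC(C)=O)[C@H](O[Si](CC)(CC)CC)[C@@H]2COC(C)(C)O2 | intermediate
26 | 13-alcohol | C=C([Si](C)(C)C)CC[C@H](OC(C)=O)[C@@]1(C)[C@@H](OC(C)=O)[C@@H](O)[C@@H](O[Si](C)(C)C(C)(C)C)C(=C)[C@@H]1[C@H](OC(C)=O)[C@H](O[Si](CC)(CC)CC)[C@@H]2COC(C)(C)O2 | intermediate
27 | 13-(4-methylpentanoate) | C=C([Si](C)(C)C)CC[C@H](OC(C)=O)[C@@]1(C)[C@@H](OC(C)=O)[C@@H](OC(=O)CCC(C)C)[C@@H](O[Si](C)(C)C(C)(C)C)C(=C)[C@@H]1[C@H](OC(C)=O)[C@H](O[Si](CC)(CC)CC)[C@@H]2COC(C)(C)O2 | intermediate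
28 | 2-iodoalkene (I on C5) | C=C(I)CC[C@H](OC(C)=O)[C@@]1(C)[C@@H](OC(C)=O)[C@@H](OC(=O)CCC(C)C)[C@@H](O[Si](C)(C)C(C)(C)C)C(=C)[C@@H]1[C@H](OC(C)=O)[C@H](O[Si](CC)(CC)CC)[C@@H]2COC(C)(C)O2 | intermediate
29 | 8-alcohol | C=C(I)CC[C@H](OC(C)=O)[C@@]1(C)[C@@H](OC(C)=O)[C@@H](OC(=O)CCC(C)C)[C@@H](O[Si](C)(C)C(C)(C)C)C(=C)[C@@H]1[C@H](OC(C)=O)[C@H](O)[C@@H]2COC(C)(C)O2 | intermediate
30 | 8-ketone | C=C(I)CC[C@H](OC(C)=O)[C@@]1(C)[C@@H](OC(C)=O)[C@@H](OC(=O)CCC(C)C)[C@@H](O[Si](C)(C)C(C)(C)C)C(=C)[C@@H]1[C@H](OC(C)=O)C(=O)[C@@H]2COC(C)(C)O2 | intermediate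
31 | 6,7-diol | C=C(I)CC[C@H](OC(C)=O)[C@@]1(C)[C@@H](OC(C)=O)[C@@H](OC(=O)CCC(C)C)[C@@H](O[Si](C)(C)C(C)(C)C)C(=C)[C@@H]1[C@H](OC(C)=O)C(=O)[C@@H](O)CO | intermediate
32 | 6-O-triethylsilyl ether (7-hydroxy-8-ketone) | C=C(I)CC[C@H](OC(C)=O)[C@@]1(C)[C@@H](OC(C)=O)[C@@H](OC(=O)CCC(C)C)[C@@H](O[Si](C)(C)C(C)(C)C)C(=C)[C@@H]1[C@H](OC(C)=O)C(=O)[C@@H](O)CO[Si](CC)(CC)CC | intermediate
33 | 7-O-(2-bromopropanoyl) ester (bromide epimers) | C=C(I)CC[C@H](OC(C)=O)[C@@]1(C)[C@@H](OC(C)=O)[C@@H](OC(=O)CCC(C)C)[C@@H](O[Si](C)(C)C(C)(C)C)C(=C)[C@@H]1[C@H](OC(C)=O)C(=O)[C@@H](OC(=O)C(C)Br)CO[Si](CC)(CC)CC | intermediate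
34 | hydroxy lactone (C7, C8, C17 as in the target) | C=C(I)CC[C@H](OC(C)=O)[C@@]1(C)[C@@H](OC(C)=O)[C@@H](OC(=O)CCC(C)C)[C@@H](O[Si](C)(C)C(C)(C)C)C(=C)[C@@H]1[C@H](OC(C)=O)[C@]1(O)[C@@H](C)C(=O)O[C@H]1CO[Si](CC)(CC)CC | intermediate
35 | 6-alcohol | C=C(I)CC[C@H](OC(C)=O)[C@@]1(C)[C@@H](OC(C)=O)[C@@H](OC(=O)CCC(C)C)[C@@H](O[Si](C)(C)C(C)(C)C)C(=C)[C@@H]1[C@H](OC(C)=O)[C@]1(O)[C@@H](C)C(=O)O[C@H]1CO | intermediate
36 | 6-aldehyde | C=C(I)CC[C@H](OC(C)=O)[C@@]1(C)[C@@H](OC(C)=O)[C@@H](OC(=O)CCC(C)C)[C@@H](O[Si](C)(C)C(C)(C)C)C(=C)[C@@H]1[C@H](OC(C)=O)[C@]1(O)[C@@H](C)C(=O)O[C@H]1C=O | intermediate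
37 | macrocyclic 6-alcohol (C6 epimers; 12-OSi; 11(20)-ene) | C=C1CC[C@H](OC(C)=O)[C@@]2(C)[C@@H](OC(C)=O)[C@@H](OC(=O)CCC(C)C)[C@@H](O[Si](C)(C)C(C)(C)C)C(=C)[C@@H]2[C@H](OC(C)=O)[C@]2(O)[C@@H](C)C(=O)O[C@H]2C1O | intermediate
38 | 5(16)-en-6-one | C=C1CC[C@H](OC(C)=O)[C@@]2(C)[C@@H](OC(C)=O)[C@@H](OC(=O)CCC(C)C)[C@@H](O[Si](C)(C)C(C)(C)C)C(=C)[C@@H]2[C@H](OC(C)=O)[C@]2(O)[C@@H](C)C(=O)O[C@H]2C1=O | intermediate
39 | (6R)-alcohol | C=C1CC[C@H](OC(C)=O)[C@@]2(C)[C@@H](OC(C)=O)[C@@H](OC(=O)CCC(C)C)[C@@H](O[Si](C)(C)C(C)(C)C)C(=C)[C@@H]2[C@H](OC(C)=O)[C@]2(O)[C@@H](C)C(=O)O[C@H]2[C@@H]1O | intermediate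
40 | (6S)-chloride | C=C1CC[C@H](OC(C)=O)[C@@]2(C)[C@@H](OC(C)=O)[C@@H](OC(=O)CCC(C)C)[C@@H](O[Si](C)(C)C(C)(C)C)C(=C)[C@@H]2[C@H](OC(C)=O)[C@]2(O)[C@@H](C)C(=O)O[C@H]2[C@H]1Cl | intermediate
41 | 12-alcohol | C=C1CC[C@H](OC(C)=O)[C@@]2(C)[C@@H](OC(C)=O)[C@@H](OC(=O)CCC(C)C)[C@@H](O)C(=C)[C@@H]2[C@H](OC(C)=O)[C@]2(O)[C@@H](C)C(=O)O[C@H]2[C@H]1Cl | intermediate
42 | 11,20-epoxy 12-alcohol | C=C1CC[C@H](OC(C)=O)[C@@]2(C)[C@@H](OC(C)=O)[C@@H](OC(=O)CCC(C)C)[C@@H](O)[C@]3(CO3)[C@@H]2[C@H](OC(C)=O)[C@]2(O)[C@@H](C)C(=O)O[C@H]2[C@H]1Cl | intermediate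
43 | CNP0196150.1 | C=C1CC[C@H](OC(C)=O)[C@@]2(C)[C@@H](OC(C)=O)[C@@H](OC(=O)CCC(C)C)[C@@H](OC(C)=O)[C@]3(CO3)[C@@H]2[C@H](OC(C)=O)[C@]2(O)[C@@H](C)C(=O)O[C@H]2[C@H]1Cl | target

**Summary**

Total step count: 36. Longest linear sequence: 30 steps (steps 1–3, 6, 9–12, 15–36).

Three steps most likely to fail:

Step 10. The C13 enolate may close 1,4 onto C20 instead of 1,2 onto C12, the C1 addition may pass through a closed transition state and give the cis ring fusion, or the aldol may revert or dehydrate in base. Fallback from 12 to 14: DBU (0.1 equiv) in CH2Cl2 at −20 °C should stop after the addition–elimination at methylidene enal lactone 13, which is then isolated. Me3SiOTf/Et3N (CH2Cl2, −78 °C) converts its C14 ketone into the trimethylsilyl enol ether F1. MgBr2·OEt2 (CH2Cl2, −78 °C) then closes C12–C13 by an intramolecular Mukaiyama aldol addition, which can only be 1,2, and aqueous work-up returns 14.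

Step 30. Intermolecular coupling and reduction of the carbon–iodine bond may outrun closure of the ten-membered ring. Fallback from 35 to 38: TEMPO/PhI(OAc)2 in MeCN/H2O oxidises the primary alcohol to the C6 carboxylic acid F3. EtSH, EDC·HCl and DMAP give the S-ethyl thioester F4. (Me3Sn)2 with Pd(PPh3)4 (toluene, 80 °C) gives the alkenylstannane thioester F5. Pd2(dba)3, P(2-furyl)3 and CuTC (copper thiophene-2-carboxylate, Cu(O2CC4H3S)) in THF at high dilution then close the ring by an intramolecular thioester–stannane ketone synthesis (Liebeskind–Srogl coupling) and give enone 38 directly.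

Step 27. The bromide may be reduced without ring closure, or the tethered enolate may add to the wrong face of the C8 ketone. Fallback from 32 to 34: an intermolecular Reformatsky addition of ethyl 2-bromopropanoate (Zn, THF, 0 °C) to α-hydroxy ketone 32. The zinc alkoxide of the free 7-OH chelates the C8 carbonyl, so the reagent should add anti to the C6 arm and give the dihydroxy ester F2 with the required C8 configuration. PPTS in toluene at 60 °C lactonises O7 onto the ester (C17 equilibrates to the methyl trans to C9) and returns 34.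

**Further compounds**

F1 | step 10 | trimethylsilyl enol ether of 13 (C14–OSiMe3, C13=C14) | C[C@@]1(C(O[Si](C)(C)C)=COCc2ccc(OC)cc2)C(=O)O[C@H]([C@H](O[Si](CC)(CC)CC)[C@@H]2COC(C)(C)O2)[C@H]1C(=C)C=O
F2 | step 27 | 7,8-dihydroxy ethyl ester (C8 as in the target, C17 epimers) | C=C(I)CC[C@H](OC(C)=O)[C@@]1(C)[C@@H](OC(C)=O)[C@@H](OC(=O)CCC(C)C)[C@@H](O[Si](C)(C)C(C)(C)C)C(=C)[C@@H]1[C@H](OC(C)=O)[C@](O)(C(C)C(=O)OCC)[C@@H](O)CO[Si](CC)(CC)CC
F3 | step 30 | C6 carboxylic acid | C=C(I)CC[C@H](OC(C)=O)[C@@]1(C)[C@@H](OC(C)=O)[C@@H](OC(=O)CCC(C)C)[C@@H](O[Si](C)(C)C(C)(C)C)C(=C)[C@@H]1[C@H](OC(C)=O)[C@]1(O)[C@@H](C)C(=O)O[C@H]1C(=O)O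
F4 | step 30 | C6 S-ethyl thioester | C=C(I)CC[C@H](OC(C)=O)[C@@]1(C)[C@@H](OC(C)=O)[C@@H](OC(=O)CCC(C)C)[C@@H](O[Si](C)(C)C(C)(C)C)C(=C)[C@@H]1[C@H](OC(C)=O)[C@]1(O)[C@@H](C)C(=O)O[C@H]1C(=O)SCC
F5 | step 30 | C5 trimethylstannyl alkene S-ethyl thioester | C=C([Sn](C)(C)C)CC[C@H](OC(C)=O)[C@@]1(C)[C@@H](OC(C)=O)[C@@H](OC(=O)CCC(C)C)[C@@H](O[Si](C)(C)C(C)(C)C)C(=C)[C@@H]1[C@H](OC(C)=O)[C@]1(O)[C@@H](C)C(=O)O[C@H]1C(=O)SCC
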